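J, the product, is made from dissolved X, and X comes out of solid L, so I look first at what feeds the solution.

- south-east: L 0.010 M; Q 0.50 mM; the very flask that is asked about, followed so far
- flask: L 0.010 M; Q 0.50 mM; time 10 h

south-east run (percent of the L charged)

| time / min | J / % | X / % |
|---|---|---|
| 3.00 | 0.3 | 0.6 |
| 10.0 | 0 | 0.6 |
| 15.0 | 0.6 | 1.9 |
| 25.0 | 0.1 | 4.5 |
| 40.0 | 0 | 5.6 |
| 50.0 | 0.8 | 7.4 |

(each reading ± 0.5 percentage points)

- solid, in amounts per volume of the solution: L
- the analysis behind the earlier runs scatters by 0.5 percentage points, standard deviation
- at the start none of L is in solution
- X is what L becomes in solution
- X means what is dissolved; the solid is not counted in it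

* the J standing at 10 h, as a percentage of the L charged
* concentration of X in solution at 2.5 h, in percent of saturation
* the change that raises the amount of J at 10 h, in percent of the L charged most ("none" if none brings more than 2 percentage points) (larch / ash / oak / none)
* amount of J at 10 h, in percent of the L charged, after oak

- larch: doubling the solubility of L, all else as stated
- ash: doubling the dissolution coefficient of L, all else as stated
- oak: doubling the amount of Q, all else as stated

1. I take the dissolving to follow one concentration, the gap between [X] and saturation, and not the amount of L lying there while solid is left. That makes it zero-order in L.

2. My first way to the rate uses the X reading at 25.0 min, which gives 1.08 mM/h. My second way uses the gain from then to 50.0 min, which gives 0.696 mM/h, less than the first.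

3. The two ways part, and they share one reading. Either the rate really falls, or that reading stands high, which lifts the first way and lowers the second. So I leave it out: the reading at 40.0 min gives 0.840 mM/h, and the reading at 50.0 min gives 0.888 mM/h. These two stand close, so I read the shared reading as the one that cheats: it lies 0.8 percentage points above the line through the reading at 50.0 min, against a scatter of 0.5 points.

4. I therefore keep 0.888 mM/h as the feed, the concentration of X entering the solution per hour while [X] lies far below saturation. This feed is a reading and carries the scatter of the 7.4 % behind it, which is 0.5 points. Like a time constant, the charge divided by this reading gives 11.3 h, longer than the 10 h asked. Held for 10 h, the feed comes to 88.8 % of the L charged, and a rising [X] lowers that. This estimate is my commitment. I draw no value of J from the J readings, which stand at 0.8 % at 50.0 min against a scatter of 0.5 points, and I draw no saturation from the X readings.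

5. The forecast gives 25 % for y, 55 % for sat, larch for best and 38 % for yb. On saturation it says: “with little visible curvature, so solubility is poorly fixed”.

6. This flask gives 33.1 % of J at 10 h, 24.7 % of saturation at 2.5 h against the forecast's 55 %, larch as best with a gain of 25 points, and 50.8 % after oak.

    X + Q → Q + J (k = 311 /M/h)
    X → G (k = 0.0383 /h)
    L ⇌ X, rate k3*(cs3 - [X]) while solid is left; crystals form when [X] > cs3 (solubility = 6.90 mM, k = 0.147 /h)

7. Counting X, J and G at 10 h, this flask has passed 7.01 mM into solution, less than the 8.88 mM of the feed held throughout. For the neighbour charged with 0.017 M of L, the same feed held throughout comes to 52.2 % of its larger charge. That neighbour has passed 7.01 mM, about the same as this flask, and it holds 19.5 % of its own charge as J.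

(The readings stem from a simulated flask from invented constants; noise was put on by code.)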